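The route rests on cutting the C5–C6 bond of ring A, which joins the gem-dimethyl carbon C5 to the spiro carbon C6. Since C6 sits β to a ring B carbonyl at C10, a tertiary C5 radical can forge this crowded bond by conjugate addition. In one operation an iron hydride converts a methallyl terminus into that radical, closes ring A 6-exo onto a cyclohexenone, builds both fully substituted carbons and sets C6 under the control of a C3 silyloxy group. The precursor is a 3-alkenylcyclohex-2-enone whose (Z)-trisubstituted alkene (C1=C2) carries the C3 silyl ether and the methallyl group. The C10 ketone then provides the C9 methyl and C10 bromide, and ring A is adjusted last.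

Key step: step 7

Remarks on the chemistry:
- Atom labels C1–C11 are those of the target (ring A: C1(Me)=C2–C3–C4–C5Me2–C6; ring B: C6–C7–C8–C9–C10–C11) and serve as locants in all spiro names.
- 2-Methylallylmagnesium chloride is taken as the commercial THF solution.
- (Ipc)2BOMe denotes the B-methoxydiisopinocampheylborane prepared from (−)-α-pinene.
- The C3 stereocentre made in step 3 is a relay only: it is oxidised in step 12 and set again in step 14.
- The C6 descriptor changes from R to S at compound 25 only because the CIP priorities change when bromine enters at C4; the spatial arrangement at C6 is unchanged from 13 onward.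

Step 1
Reactants: 1 cyclohexane-1,3-dione
Product: 2 3-oxocyclohex-1-en-1-yl trifluoromethanesulfonate
Conditions: Tf2O, pyridine, CH2Cl2, −78 → 0 °C
Reagents that add atoms: trifluoromethanesulfonic anhydride, O=S(=O)(OS(=O)(=O)C(F)(F)F)C(F)(F)F
Why: O-sulfonylation of the enol form of the 1,3-diketone (enol triflate formation) gives the vinylogous acyl triflate, the usual entry to 3-functionalised cyclohexenones.

Step 2
Reactants: 2 3-oxocyclohex-1-en-1-yl trifluoromethanesulfonate
Product: 3 3-(4,4,5,5-tetramethyl-1,3,2-dioxaborolan-2-yl)cyclohex-2-en-1-one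
Conditions: B2pin2, PdCl2(PPh3)2 (3 mol %), PPh3 (6 mol %), K2CO3, dioxane, 80 °C
Reagents that add atoms: bis(pinacolato)diboron, CC1(C)OB(OC1(C)C)B1OC(C)(C)C(C)(C)O1
Why: Miyaura borylation of a β-triflyloxy enone is an established way to β-boryl enones, and the weak carbonate base spares the electrophilic product.

Step 3
Reactants: 4 but-2-ynal; 5 2-methylallylmagnesium chloride
Product: 8 (4R)-2-methylhept-1-en-5-yn-4-ol, via methallylborane 6 (not isolated), via borinate 7 (not isolated)
Conditions: (Ipc)2BOMe, Et2O, −78 → 23 °C; then 4, −78 °C; then aq NaOH, H2O2, 0 → 23 °C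
Reagents that add atoms: none
Why: Brown allylboration through a closed chair transition state, in which the isopinocampheyl groups derived from (−)-α-pinene steer the methallyl group to the aldehyde face that gives the 4R carbinol, followed by oxidative cleavage of the borinate.

Step 4
Reactants: 8 (4R)-2-methylhept-1-en-5-yn-4-ol
Product: 10 (4R,5Z)-6-iodo-2-methylhepta-1,5-dien-4-ol, via alkenylalanate 9 (not isolated)
Conditions: NaAlH2(OCH2CH2OMe)2, THF, 0 → 23 °C; EtOAc, 0 °C; then I2, THF, −78 → 0 °C
Reagents that add atoms: iodine, II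
Why: hydroxyl-directed trans-hydroalumination of the propargylic alcohol places aluminium on the distal alkyne carbon inside a five-membered alkoxyaluminate, and iodinolysis with retention gives the (Z)-iodoalkene with iodine cis to the carbinol carbon, while the isolated 1,1-disubstituted alkene is inert.

Step 5
Reactants: 10 (4R,5Z)-6-iodo-2-methylhepta-1,5-dien-4-ol
Product: 11 tert-butyl{[(4R,5Z)-6-iodo-2-methylhepta-1,5-dien-4-yl]oxy}dimethylsilane
Conditions: TBSCl, imidazole, DMF, 23 °C
Reagents that add atoms: tert-butylchlorodimethylsilane, CC(C)(C)[Si](C)(C)Cl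
Why: routine silylation of a secondary alcohol, which protects the carbinol from the strong bases used later and supplies the bulky group that steers the key step.

Step 6
Reactants: 11 tert-butyl{[(4R,5Z)-6-iodo-2-methylhepta-1,5-dien-4-yl]oxy}dimethylsilane; 3 3-(4,4,5,5-tetramethyl-1,3,2-dioxaborolan-2-yl)cyclohex-2-en-1-one
Product: 12 3-[(2Z,4R)-4-(tert-butyldimethylsilyloxy)-6-methylhepta-2,6-dien-2-yl]cyclohex-2-en-1-one
Conditions: Pd(dppf)Cl2 (5 mol %), K3PO4, THF/H2O (10:1), 50 °C
Reagents that add atoms: none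
Why: Suzuki–Miyaura coupling of an alkenyl iodide with an alkenyl boronate proceeds with retention at both sp2 carbons, so the (Z)-geometry that holds C3 and C6 on the same side of C1=C2 is carried into the dienone.

Step 7
Reactants: 12 3-[(2Z,4R)-4-(tert-butyldimethylsilyloxy)-6-methylhepta-2,6-dien-2-yl]cyclohex-2-en-1-one
Product: 13 (3R,6R)-3-(tert-butyldimethylsilyloxy)-1,5,5-trimethylspiro[5.5]undec-1-en-10-one
Conditions: Fe(acac)3 (0.3 equiv), PhSiH3 (2.5 equiv), EtOH/HOCH2CH2OH (5:1), 0.03 M, 60 °C; chromatographic removal of the C6 epimer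
Reagents that add atoms: none
Why: The iron hydride formed from Fe(acac)3 and PhSiH3 transfers a hydrogen atom to the terminal CH2 of the electron-rich 1,1-disubstituted alkene (Markovnikov) to give the tertiary C5 radical, which adds to the enone β-carbon C6; the α-keto radical at C11 is then reduced by divalent iron to the enolate and protonated by ethanol, which returns trivalent iron. The closest known reaction type is the metal-hydride hydrogen-atom-transfer reductive olefin coupling (radical conjugate addition), which is established for intramolecular closures that join two fully substituted carbons. Ring A closes in a 6-exo-trig mode through a half-chair transition state whose cis C1=C2 bond already spans C3 and C6. The new stereocentre C6 is controlled by C3: the silyloxy group stays pseudoequatorial because a pseudoaxial one would clash with a C5 methyl, and the flat sp2 carbon C11, not the C7 methylene, takes the crowded site between the two C5 methyls, so C5 should bond to the enone face that gives 6R; the C6 epimer is a separable diastereomer and is removed here because C3 is oxidised later. The step needs chemoselective hydrogen-atom transfer, which the higher reactivity of the isolated 1,1-disubstituted alkene over the electron-poor trisubstituted dienone should secure, and it needs the (Z)-alkene fixed in step 4.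

Step 8
Reactants: 13 (3R,6R)-3-(tert-butyldimethylsilyloxy)-1,5,5-trimethylspiro[5.5]undec-1-en-10-one
Product: 17 (3R,6R)-3-(tert-butyldimethylsilyloxy)-1,5,5-trimethyl-9-methylidenespiro[5.5]undec-1-en-10-one, via lithium enolate 14 (not isolated), via Mannich base 15 (not isolated), via ammonium iodide 16 (not isolated)
Conditions: LiN(i-Pr)2, THF, −78 °C; Me2N=CH2+ I−, −78 → 23 °C; MeI, CH2Cl2, 23 °C; then aq NaHCO3, 23 °C
Reagents that add atoms: dimethyl(methylidene)ammonium iodide, C=[N+](C)C.[I-]
Why: kinetic deprotonation occurs at C9 and not at the neopentyl C11 beside the spiro carbon, and Mannich reaction, N-methylation and elimination of trimethylamine (α-methylenation through a Mannich base) place the future methyl carbon on C9.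

Step 9
Reactants: 17 (3R,6R)-3-(tert-butyldimethylsilyloxy)-1,5,5-trimethyl-9-methylidenespiro[5.5]undec-1-en-10-one
Product: 19 (3R,6R)-3-(tert-butyldimethylsilyloxy)-1,5,5,9-tetramethylspiro[5.5]undeca-1,9-dien-10-yl trifluoromethanesulfonate, via lithium enolate 18 (not isolated)
Conditions: LiBH(s-Bu)3, THF, −78 °C; then PhNTf2, −78 → 0 °C
Reagents that add atoms: N-phenylbis(trifluoromethanesulfonimide), O=S(=O)(N(c1ccccc1)S(=O)(=O)C(F)(F)F)C(F)(F)F
Why: conjugate hydride addition to the exocyclic enone creates the C9 methyl group and the C9=C10 enolate regiospecifically, and O-triflation traps it (reductive enolate triflation), so no enolisation toward C11 can interfere.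

Step 10
Reactants: 19 (3R,6R)-3-(tert-butyldimethylsilyloxy)-1,5,5,9-tetramethylspiro[5.5]undeca-1,9-dien-10-yl trifluoromethanesulfonate
Product: 20 tert-butyl{[(3R,6R)-10-bromo-1,5,5,9-tetramethylspiro[5.5]undeca-1,9-dien-3-yl]oxy}dimethylsilane
Conditions: Ni(cod)2 (10 mol %), LiBr (3 equiv), DMA/THF (1:3), 23 °C
Reagents that add atoms: lithium bromide, [Li+].[Br-]
Why: zerovalent nickel inserts into the C–O bond of the enol triflate, triflate is exchanged for bromide and C–Br reductive elimination releases the alkenyl bromide (nickel-catalysed halogenation of enol triflates) under conditions that leave the silyl ether and the ring A alkene untouched.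

Step 11
Reactants: 20 tert-butyl{[(3R,6R)-10-bromo-1,5,5,9-tetramethylspiro[5.5]undeca-1,9-dien-3-yl]oxy}dimethylsilane
Product: 21 (3R,6R)-10-bromo-1,5,5,9-tetramethylspiro[5.5]undeca-1,9-dien-3-ol
Conditions: Bu4NF, THF, 0 → 23 °C
Reagents that add atoms: none
Why: fluoride-induced desilylation frees the allylic alcohol without touching the alkenyl bromide.

Step 12
Reactants: 21 (3R,6R)-10-bromo-1,5,5,9-tetramethylspiro[5.5]undeca-1,9-dien-3-ol
Product: 22 (6R)-10-bromo-1,5,5,9-tetramethylspiro[5.5]undeca-1,9-dien-3-one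
Conditions: Dess–Martin periodinane, NaHCO3, CH2Cl2, 23 °C
Reagents that add atoms: none
Why: Dess–Martin oxidation of the allylic alcohol gives the ring A enone, whose carbonyl makes C4 accessible as an enolate carbon.

Step 13
Reactants: 22 (6R)-10-bromo-1,5,5,9-tetramethylspiro[5.5]undeca-1,9-dien-3-one
Product: 25 (4S,6S)-4,10-dibromo-1,5,5,9-tetramethylspiro[5.5]undeca-1,9-dien-3-one, via lithium dienolate 23 (not isolated), via silyl dienol ether 24 (not isolated)
Conditions: LiN(i-Pr)2, THF, −78 °C; Me3SiCl; then NBS, THF, −78 → 0 °C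
Reagents that add atoms: N-bromosuccinimide, O=C1CCC(=O)N1Br
Why: kinetic α′-deprotonation at C4 and bromination of the cross-conjugated silyl dienol ether (α′-bromination of an enone) should deliver bromine anti to the pseudoaxial C7 methylene, because ring A places C11, whose neighbour C10 is sp2, in the pseudoequatorial site beside the C1 methyl, which leaves bromine equatorial and cis to C11.

Step 14
Reactants: 25 (4S,6S)-4,10-dibromo-1,5,5,9-tetramethylspiro[5.5]undeca-1,9-dien-3-one
Product: 26 (3S,4S,6S)-4,10-dibromo-1,5,5,9-tetramethylspiro[5.5]undeca-1,9-dien-3-ol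
Conditions: NaBH4, CeCl3·7H2O, MeOH, −78 °C
Reagents that add atoms: none
Why: Luche 1,2-reduction, in which the small borohydride should add along the axial trajectory at C3 so that the new hydroxyl is pseudoequatorial, trans to the equatorial C4 bromine and cis to C7 (3S), with both C–Br bonds and both alkenes left intact.

Compound list
1 | cyclohexane-1,3-dione | O=C1CCCC(=O)C1 | starting material
2 | 3-oxocyclohex-1-en-1-yl trifluoromethanesulfonate | O=C1C=C(OS(=O)(=O)C(F)(F)F)CCC1 | intermediate
3 | 3-(4,4,5,5-tetramethyl-1,3,2-dioxaborolan-2-yl)cyclohex-2-en-1-one | O=C1C=C(B2OC(C)(C)C(C)(C)O2)CCC1 | intermediate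
4 | but-2-ynal | CC#CC=O | starting material
5 | 2-methylallylmagnesium chloride | C=C(C)C[Mg]Cl | starting material
6 | B-(2-methylallyl)diisopinocampheylborane, Ipc groups from (−)-α-pinene | C=C(C)CB([C@H]1C[C@H]2C[C@@H]([C@@H]1C)C2(C)C)[C@H]1C[C@H]2C[C@@H]([C@@H]1C)C2(C)C | intermediate
7 | (4R)-2-methylhept-1-en-5-yn-4-yl diisopinocampheylborinate | C=C(C)C[C@@H](OB([C@H]1C[C@H]2C[C@@H]([C@@H]1C)C2(C)C)[C@H]1C[C@H]2C[C@@H]([C@@H]1C)C2(C)C)C#CC | intermediate
8 | (4R)-2-methylhept-1-en-5-yn-4-ol | C=C(C)C[C@@H](O)C#CC | intermediate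
9 | sodium 2,2-bis(2-methoxyethoxy)-3-methyl-5-(2-methylallyl)-2,5-dihydro-1,2-oxaluminol-2-uide, (5R) | CC1=C[C@@H](CC(C)=C)O[Al-]1(OCCOC)OCCOC.[Na+] | intermediate
10 | (4R,5Z)-6-iodo-2-methylhepta-1,5-dien-4-ol | C=C(C)C[C@@H](O)/C=C(/C)I | intermediate
11 | tert-butyl{[(4R,5Z)-6-iodo-2-methylhepta-1,5-dien-4-yl]oxy}dimethylsilane | C=C(C)C[C@@H](O[Si](C)(C)C(C)(C)C)/C=C(/C)I | intermediate
12 | 3-[(2Z,4R)-4-(tert-butyldimethylsilyloxy)-6-methylhepta-2,6-dien-2-yl]cyclohex-2-en-1-one | C=C(C)C[C@@H](O[Si](C)(C)C(C)(C)C)/C=C(/C)C1=CC(=O)CCC1 | intermediate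
13 | (3R,6R)-3-(tert-butyldimethylsilyloxy)-1,5,5-trimethylspiro[5.5]undec-1-en-10-one | CC1=C[C@H](O[Si](C)(C)C(C)(C)C)CC(C)(C)[C@]12CCCC(=O)C2 | intermediate
14 | lithium C9=C10 enolate of 13 | CC1=C[C@H](O[Si](C)(C)C(C)(C)C)CC(C)(C)[C@]12CCC=C(O[Li])C2 | intermediate
15 | (3R,6R)-3-(tert-butyldimethylsilyloxy)-9-[(dimethylamino)methyl]-1,5,5-trimethylspiro[5.5]undec-1-en-10-one, C9 epimers | CC1=C[C@H](O[Si](C)(C)C(C)(C)C)CC(C)(C)[C@]12CCC(CN(C)C)C(=O)C2 | intermediate
16 | trimethylammonium iodide derived from 15, C9 epimers | CC1=C[C@H](O[Si](C)(C)C(C)(C)C)CC(C)(C)[C@]12CCC(C[N+](C)(C)C)C(=O)C2.[I-] | intermediate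
17 | (3R,6R)-3-(tert-butyldimethylsilyloxy)-1,5,5-trimethyl-9-methylidenespiro[5.5]undec-1-en-10-one | CC1=C[C@H](O[Si](C)(C)C(C)(C)C)CC(C)(C)[C@]12CCC(=C)C(=O)C2 | intermediate
18 | lithium (3R,6R)-3-(tert-butyldimethylsilyloxy)-1,5,5,9-tetramethylspiro[5.5]undeca-1,9-dien-10-olate | CC1=C[C@H](O[Si](C)(C)C(C)(C)C)CC(C)(C)[C@]12CCC(C)=C(O[Li])C2 | intermediate
19 | (3R,6R)-3-(tert-butyldimethylsilyloxy)-1,5,5,9-tetramethylspiro[5.5]undeca-1,9-dien-10-yl trifluoromethanesulfonate | CC1=C[C@H](O[Si](C)(C)C(C)(C)C)CC(C)(C)[C@]12CCC(C)=C(OS(=O)(=O)C(F)(F)F)C2 | intermediate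
20 | tert-butyl{[(3R,6R)-10-bromo-1,5,5,9-tetramethylspiro[5.5]undeca-1,9-dien-3-yl]oxy}dimethylsilane | CC1=C[C@H](O[Si](C)(C)C(C)(C)C)CC(C)(C)[C@]12CCC(C)=C(Br)C2 | intermediate
21 | (3R,6R)-10-bromo-1,5,5,9-tetramethylspiro[5.5]undeca-1,9-dien-3-ol | CC1=C[C@H](O)CC(C)(C)[C@]12CCC(C)=C(Br)C2 | intermediate
22 | (6R)-10-bromo-1,5,5,9-tetramethylspiro[5.5]undeca-1,9-dien-3-one | CC1=CC(=O)CC(C)(C)[C@]12CCC(C)=C(Br)C2 | intermediate
23 | lithium C3=C4 dienolate of 22 | CC1=CC(O[Li])=CC(C)(C)[C@]12CCC(C)=C(Br)C2 | intermediate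
24 | 3-trimethylsilyloxy C3=C4 dienol ether of 22 | CC1=CC(O[Si](C)(C)C)=CC(C)(C)[C@]12CCC(C)=C(Br)C2 | intermediate
25 | (4S,6S)-4,10-dibromo-1,5,5,9-tetramethylspiro[5.5]undeca-1,9-dien-3-one | CC1=CC(=O)[C@@H](Br)C(C)(C)[C@]12CCC(C)=C(Br)C2 | intermediate
26 | (3S,4S,6S)-4,10-dibromo-1,5,5,9-tetramethylspiro[5.5]undeca-1,9-dien-3-ol | CC1=C[C@H](O)[C@@H](Br)C(C)(C)[C@]12CCC(C)=C(Br)C2 | target

Total step count: 14. Longest linear sequence: 12 steps (4 to 26, steps 3–14).

Steps most likely to fail

Step 7. Hydride transfer may stray to the conjugated dienone, the C5 radical may be reduced before it closes ring A, and the face selectivity relayed from C3 to C6 may be modest. The fallback keeps the same bond formation but generates the C5 radical without a metal hydride; it sets out from 11 and returns at 13. Mukaiyama hydration of the 1,1-disubstituted alkene of 11 (Co(acac)2, PhSiH3, O2, THF, then reductive work-up) should give the tertiary alcohol (4R,5Z)-4-(tert-butyldimethylsilyloxy)-6-iodo-2-methylhept-5-en-2-ol F1. Suzuki–Miyaura coupling of F1 with 3 under the conditions of step 6 should give 3-[(2Z,4R)-4-(tert-butyldimethylsilyloxy)-6-hydroxy-6-methylhept-2-en-2-yl]cyclohex-2-en-1-one F2. Acylation with chloro N-phthalimidoyl oxalate (Et3N, DMAP, CH2Cl2) should give the tert-alkyl N-phthalimidoyl oxalate of F2, F3. Visible-light photoredox fragmentation of F3 (Ru(bpy)3(PF6)2, Hantzsch ester, i-Pr2NEt·HBF4, THF/CH2Cl2, blue light, 23 °C) loses two CO2 and phthalimide, and the tertiary radical should close ring A by the same 6-exo conjugate addition to give 13.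

Step 13. Bromine may enter C4 on the wrong face, or the enolate may drift toward the γ-methyl position. The fallback sets C4 by proton delivery instead of bromine delivery; it sets out from 22 and returns at 25. If the conditions of step 13 give mainly the C4 epimer (4R,6S)-4,10-dibromo-1,5,5,9-tetramethylspiro[5.5]undeca-1,9-dien-3-one F4, this is deprotonated with LiN(SiMe3)2 (THF, −78 °C) to lithium (6S)-4,10-dibromo-1,5,5,9-tetramethylspiro[5.5]undeca-1,3,9-trien-3-olate F5. Kinetic protonation of F5 with acetic acid at −78 °C should put the proton on the face that bromine preferred, which inverts C4 and gives 25.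

Step 14. Hydride delivery may prefer the face away from the axial C5 methyl, which would give the cis bromohydrin. The fallback makes that isomer on purpose and inverts it; it sets out from 25 and returns at 26. Reduction with the bulky i-Bu2AlH (CH2Cl2, −78 °C) should give (3R,4S,6S)-4,10-dibromo-1,5,5,9-tetramethylspiro[5.5]undeca-1,9-dien-3-ol F6. Mitsunobu inversion of F6 (4-nitrobenzoic acid, PPh3, DIAD, toluene, 0 → 23 °C) should give (3S,4S,6S)-4,10-dibromo-1,5,5,9-tetramethylspiro[5.5]undeca-1,9-dien-3-yl 4-nitrobenzoate F7. Methanolysis of F7 (K2CO3, MeOH, 0 °C) should give 26.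

Further compounds
F1 | step 7 | (4R,5Z)-4-(tert-butyldimethylsilyloxy)-6-iodo-2-methylhept-5-en-2-ol | CC(C)(O)C[C@@H](O[Si](C)(C)C(C)(C)C)/C=C(/C)I
F2 | step 7 | 3-[(2Z,4R)-4-(tert-butyldimethylsilyloxy)-6-hydroxy-6-methylhept-2-en-2-yl]cyclohex-2-en-1-one | CC(C)(O)C[C@@H](O[Si](C)(C)C(C)(C)C)/C=C(/C)C1=CC(=O)CCC1
F3 | step 7 | (4R,5Z)-4-(tert-butyldimethylsilyloxy)-2-methyl-6-(3-oxocyclohex-1-en-1-yl)hept-5-en-2-yl N-phthalimidoyl oxalate | CC(C)(OC(=O)C(=O)ON1C(=O)c2ccccc2C1=O)C[C@@H](O[Si](C)(C)C(C)(C)C)/C=C(/C)C1=CC(=O)CCC1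
F4 | step 13 | (4R,6S)-4,10-dibromo-1,5,5,9-tetramethylspiro[5.5]undeca-1,9-dien-3-one | CC1=CC(=O)[C@H](Br)C(C)(C)[C@]12CCC(C)=C(Br)C2
F5 | step 13 | lithium (6S)-4,10-dibromo-1,5,5,9-tetramethylspiro[5.5]undeca-1,3,9-trien-3-olate | CC1=CC(O[Li])=C(Br)C(C)(C)[C@]12CCC(C)=C(Br)C2
F6 | step 14 | (3R,4S,6S)-4,10-dibromo-1,5,5,9-tetramethylspiro[5.5]undeca-1,9-dien-3-ol | CC1=C[C@@H](O)[C@@H](Br)C(C)(C)[C@]12CCC(C)=C(Br)C2
F7 | step 14 | (3S,4S,6S)-4,10-dibromo-1,5,5,9-tetramethylspiro[5.5]undeca-1,9-dien-3-yl 4-nitrobenzoate | CC1=C[C@H](OC(=O)c3ccc(cc3)[N+](=O)[O-])[C@@H](Br)C(C)(C)[C@]12CCC(C)=C(Br)C2
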